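## Retrosynthetic overview

1. The C6 chloride comes from a C6 allylic alcohol with inversion. The ten-membered ring is closed last, at C5–C6, by an intramolecular Nozaki–Hiyama–Kishi coupling of a C5 alkenyl iodide with a C6 aldehyde.
2. The open-chain aldehyde comes from joining two fragments at C9–C10 by a Hosomi–Sakurai allylation of lactone aldehyde (fragment 2) with ring A allylsilane (fragment 1). The C11=C20 methylene this leaves is epoxidized under direction by the C9 hydroxyl.
3. Fragment 1 starts from 2-methylcyclohexane-1,3-dione (ring A is bought). C2 is set by a Trost allene addition, C1/C14 by CBS desymmetrization, and C3–C5 are added by B-alkyl Suzuki coupling.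
4. Fragment 2 starts from L-serine (C7). The γ-lactone is closed by a SmI2 Reformatsky reaction (C8–C17 bond), which sets C8 and C17.
5. Ring order: ring A (present from the start), γ-lactone (in fragment 2), ten-membered ring (last).

Assumption: atoms carry briarane numbers (C1–C20; lactone carbonyl C19, its methyl C18), and in step 2 the (R,R)-ligand is taken to give the S ether (otherwise the (S,S)-ligand is used).

## Route

Step 1
Reactants: 1 4-methoxybenzyl propargyl ether
Product: 2 (4-methoxybenzyloxy)allene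
Conditions: KOtBu (0.3 equiv), THF, rt
Reagents that add atoms: none
Why: Base-catalysed propargyl-to-allenyl ether isomerisation (prototropic rearrangement) gives the alkoxyallene; no stereocentre is formed.

Step 2
Reactants: 3 2-methylcyclohexane-1,3-dione; 2 (4-methoxybenzyloxy)allene
Product: 4 (S)-2-[1-(4-methoxybenzyloxy)prop-2-en-1-yl]-2-methylcyclohexane-1,3-dione
Conditions: Pd2(dba)3·CHCl3 (2.5 mol %), (R,R)-DACH-phenyl Trost ligand (7.5 mol %), PhCO2H (10 mol %), Et3N (10 mol %), CH2Cl2, rt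
Reagents that add atoms: none
Why: Trost asymmetric hydroalkylation of an alkoxyallene: zerovalent palladium forms an alkoxy-π-allyl by hydropalladation, the dione enolate attacks the oxygen-bearing terminus, and the chiral ligand sets C2 as S.

Step 3
Reactants: 4 (S)-2-[1-(4-methoxybenzyloxy)prop-2-en-1-yl]-2-methylcyclohexane-1,3-dione
Product: 5 (2R,3S)-3-hydroxy-2-[(1S)-1-(4-methoxybenzyloxy)prop-2-en-1-yl]-2-methylcyclohexan-1-one
Conditions: (R)-2-methyl-CBS-oxazaborolidine (20 mol %), catecholborane (1.1 equiv), toluene, −78 °C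
Reagents that add atoms: none
Why: Corey–Bakshi–Shibata reduction as a desymmetrisation: the catalyst gives the S carbinol and reduces the carbonyl whose reacting face is anti to the bulky alkoxyallyl group, so the hydroxyl (C14) is cis to the side chain and the quaternary C1 is fixed.

Step 4
Reactants: 5 (2R,3S)-3-hydroxy-2-[(1S)-1-(4-methoxybenzyloxy)prop-2-en-1-yl]-2-methylcyclohexan-1-one
Product: 6 (2R,3S)-3-hydroxy-2-[(1S)-1-hydroxyprop-2-en-1-yl]-2-methylcyclohexan-1-one
Conditions: DDQ (1.3 equiv), CH2Cl2/H2O (10:1), 0 °C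
Reagents that add atoms: none
Why: Oxidative PMB-ether cleavage by DDQ (hydride abstraction to the oxocarbenium ion, then hydrolysis) frees the C2 hydroxyl without touching a stereocentre.

Step 5
Reactants: 6 (2R,3S)-3-hydroxy-2-[(1S)-1-hydroxyprop-2-en-1-yl]-2-methylcyclohexan-1-one
Product: 7 di-tert-butylsilylene acetal of 6 (cis-fused 1,3-dioxa-2-silinane across O2 and O14; vinyl on C2; ketone at C10)
Conditions: tBu2Si(OTf)2, 2,6-lutidine, CH2Cl2, 0 °C
Reagents that add atoms: di-tert-butylsilyl bis(trifluoromethanesulfonate), CC(C)(C)[Si](OS(=O)(=O)C(F)(F)F)(OS(=O)(=O)C(F)(F)F)C(C)(C)C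
Why: Silylene protection of the 1,3-diol masks both hydroxyls against the bases used next and gives the cis-fused ring that later controls the face of attack at C10; no stereocentre changes.

Step 6
Reactants: 8 trimethyl(vinyl)silane
Product: 10 (1-bromovinyl)trimethylsilane, via (1,2-dibromoethyl)trimethylsilane 9 (not isolated)
Conditions: Br2, CH2Cl2, −78 °C; then Et2NH, reflux
Reagents that add atoms: bromine, BrBr
Why: Electrophilic bromine addition to the vinylsilane followed by amine-induced E2 dehydrobromination (loss of the acidic α-silyl proton) gives the α-bromovinylsilane.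

Step 7
Reactants: 7 di-tert-butylsilylene acetal of 6; 10 (1-bromovinyl)trimethylsilane
Product: 12 silylene ketone carrying the C3–C4–C5(SiMe3)=CH2 side chain, via B-alkyl-9-BBN adduct 11 (not isolated)
Conditions: 9-BBN, THF, rt; then 10, PdCl2(dppf) (5 mol %), AsPh3, Cs2CO3, DMF/H2O, rt
Reagents that add atoms: none
Why: Anti-Markovnikov hydroboration of the only monosubstituted alkene and B-alkyl Suzuki–Miyaura coupling with the alkenyl bromide build C3–C5 with C5 as a 2-silylalkene; the hindered ketone is not reduced.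

Step 8
Reactants: 12 silylene ketone carrying the C3–C4–C5(SiMe3)=CH2 side chain; 13 (iodomethyl)trimethylsilane
Product: 15 C11-(trimethylsilylmethyl) ketone (both C11 epimers), via lithium enolate 14 (not isolated)
Conditions: LiN(iPr)2, THF, −78 °C; then 13, DMPU, −78 → 0 °C
Reagents that add atoms: none
Why: Enolate alkylation (SN2): C1 is quaternary, so only C11 can be deprotonated; the new C11 centre becomes sp2 two steps later, so its configuration does not matter.

Step 9
Reactants: 15 C11-(trimethylsilylmethyl) ketone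
Product: 17 enol triflate (C10–OTf, C10=C11), via potassium enolate 16 (not isolated)
Conditions: KN(SiMe3)2, THF, −78 °C; then PhNTf2, −78 → 0 °C
Reagents that add atoms: N-phenylbis(trifluoromethanesulfonimide), O=S(=O)(N(c1ccccc1)S(=O)(=O)C(F)(F)F)C(F)(F)F
Why: Enolate O-sulfonylation gives the tetrasubstituted enol triflate regiospecifically, because C11 carries the only α-hydrogen.

Step 10
Reactants: 17 enol triflate
Product: 18 fragment 1, the ring A allylsilane (C10=C11, CH2SiMe3 on C11)
Conditions: Pd(OAc)2 (5 mol %), PPh3 (10 mol %), HCO2H, n-Bu3N, DMF, 60 °C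
Reagents that add atoms: none
Why: Palladium-catalysed formate reduction of the enol triflate (oxidative addition, formate decarboxylation, reductive elimination) replaces OTf by H and leaves the C10=C11 alkene, i.e. the allylsilane.

Step 11
Reactants: 19 L-serine
Product: 20 (S)-2,3-dihydroxypropanoic acid (L-glyceric acid)
Conditions: NaNO2, aq. HCl, 0 °C → rt
Reagents that add atoms: water, O
Why: Diazotisation of the α-amino acid proceeds with net retention (double inversion through the α-lactone), so L-serine gives the S acid that supplies C7.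

Step 12
Reactants: 20 (S)-2,3-dihydroxypropanoic acid
Product: 21 methyl (S)-2,2-dimethyl-1,3-dioxolane-4-carboxylate
Conditions: 2,2-dimethoxypropane, MeOH, p-TsOH (cat.), rt
Reagents that add atoms: 2,2-dimethoxypropane, COC(C)(C)OC; methanol, CO
Why: Acid-catalysed Fischer esterification and acetonide formation by transketalisation protect acid and diol; the stereocentre is untouched.

Step 13
Reactants: 21 methyl (S)-2,2-dimethyl-1,3-dioxolane-4-carboxylate; 22 1,3-dithiane
Product: 23 (S)-(1,3-dithian-2-yl)(2,2-dimethyl-1,3-dioxolan-4-yl)methanone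
Conditions: 22 (2.2 equiv), n-BuLi (2.1 equiv), THF, −30 °C; then 21, −78 °C; aq. NH4Cl
Reagents that add atoms: none
Why: Corey–Seebach umpolung: the lithiated dithiane is acylated by the ester, and the acidic 2-acyldithiane is deprotonated at once, which stops a second addition and keeps C7 from enolising.

Step 14
Reactants: 23 (S)-(1,3-dithian-2-yl)(2,2-dimethyl-1,3-dioxolan-4-yl)methanone
Product: 24 (S)-1-(1,3-dithian-2-yl)-2,3-dihydroxypropan-1-one
Conditions: AcOH/H2O (4:1), 40 °C
Reagents that add atoms: none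
Why: Mild acid-catalysed acetonide hydrolysis; the dithiane and the α-hydroxy ketone stereocentre survive.

Step 15
Reactants: 24 (S)-1-(1,3-dithian-2-yl)-2,3-dihydroxypropan-1-one
Product: 26 (S)-1-(1,3-dithian-2-yl)-2-hydroxy-3-(4-methoxybenzyloxy)propan-1-one, via dibutylstannylene acetal 25 (not isolated)
Conditions: Bu2SnO, MeOH, 65 °C, evaporate; then PMBCl, CsF, DMF, rt
Reagents that add atoms: 4-methoxybenzyl chloride, COc1ccc(CCl)cc1
Why: Stannylene-acetal-directed regioselective O-alkylation (Williamson type) benzylates only the primary hydroxyl (C6–O).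

Step 16
Reactants: 26 (S)-1-(1,3-dithian-2-yl)-2-hydroxy-3-(4-methoxybenzyloxy)propan-1-one; 27 2-bromopropanoyl bromide (racemic)
Product: 28 (2S)-1-(1,3-dithian-2-yl)-3-(4-methoxybenzyloxy)-1-oxopropan-2-yl 2-bromopropanoate (both bromide epimers)
Conditions: pyridine, CH2Cl2, 0 °C
Reagents that add atoms: none
Why: O-acylation of the secondary alcohol; both bromide epimers are used because that carbon becomes an enolate in the next step.

Step 17
Reactants: 28 (2S)-1-(1,3-dithian-2-yl)-3-(4-methoxybenzyloxy)-1-oxopropan-2-yl 2-bromopropanoate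
Product: 30 (3R,4S,5S)-4-(1,3-dithian-2-yl)-4-hydroxy-5-[(4-methoxybenzyloxy)methyl]-3-methyloxolan-2-one, via samarium enolate 29 (not isolated)
Conditions: SmI2 (2.2 equiv), THF, −78 °C
Reagents that add atoms: none
Why: Samarium-diiodide-promoted intramolecular Reformatsky (aldol) reaction closes the γ-lactone; in the five-membered transition state the bulky dithianyl group turns away from the C7 side chain and from the enolate methyl, which sets C8 (hydroxyl cis to C6) and C17 (methyl cis to the hydroxyl).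

Step 18
Reactants: 30 (3R,4S,5S)-4-(1,3-dithian-2-yl)-4-hydroxy-5-[(4-methoxybenzyloxy)methyl]-3-methyloxolan-2-one
Product: 31 (3R,4S,5S)-4-(1,3-dithian-2-yl)-5-[(4-methoxybenzyloxy)methyl]-3-methyl-4-(triethylsilyloxy)oxolan-2-one
Conditions: TESOTf, 2,6-lutidine, CH2Cl2, 0 °C
Reagents that add atoms: triethylsilyl trifluoromethanesulfonate, CC[Si](CC)(CC)OS(=O)(=O)C(F)(F)F
Why: Silylation of the hindered tertiary alcohol with the silyl triflate prevents α-hydroxy-aldehyde side reactions and chelation in the coupling.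

Step 19
Reactants: 31 (3R,4S,5S)-4-(1,3-dithian-2-yl)-5-[(4-methoxybenzyloxy)methyl]-3-methyl-4-(triethylsilyloxy)oxolan-2-one
Product: 32 fragment 2, (2S,3S,4R)-2-[(4-methoxybenzyloxy)methyl]-4-methyl-5-oxo-3-(triethylsilyloxy)oxolane-3-carbaldehyde
Conditions: MeI, CaCO3, MeCN/H2O (9:1), 45 °C
Reagents that add atoms: water, O
Why: Alkylative dithiane hydrolysis (S-methylation, then attack of water) unmasks the C9 aldehyde, which cannot epimerise because C8 is quaternary.

Step 20
Reactants: 18 fragment 1, the ring A allylsilane; 32 fragment 2, the lactone aldehyde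
Product: 33 coupled homoallylic alcohol (C9–OH, C11=C20 methylene; C9 and C10 configured as in the target)
Conditions: BF3·OEt2 (1.5 equiv), CH2Cl2, −78 °C
Reagents that add atoms: none
Why: Hosomi–Sakurai allylation (SE2′, open antiperiplanar transition state): C10 attacks the aldehyde from the ring face anti to the pseudoaxial C1–C2 bond of the cis-fused silylene (the face of the C1 methyl), and the open transition state gives the syn C9/C10 relationship of the target while the alkene moves to C11=C20.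

Step 21
Reactants: 33 coupled homoallylic alcohol
Product: 34 11,20-epoxide of 33 (11S)
Conditions: VO(acac)2 (5 mol %), t-BuOOH, CH2Cl2, 0 °C → rt
Reagents that add atoms: tert-butyl hydroperoxide, CC(C)(C)OO
Why: Vanadium-catalysed hydroxyl-directed epoxidation: the homoallylic C9 hydroxyl binds the peroxo-vanadium species and delivers oxygen to the axial face of the exocyclic alkene, syn to the C1 methyl, which sets C11.

Step 22
Reactants: 34 11,20-epoxide of 33
Product: 35 tetraol (free hydroxyls at C2, C8, C9, C14)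
Conditions: Bu4NF, AcOH (1:1), THF, 0 °C → rt
Reagents that add atoms: none
Why: Fluoride-mediated desilylation, buffered with acetic acid to avoid retro-aldol cleavage and lactone migration, removes the silylene and the triethylsilyl ether; the alkenylsilane, the epoxide and the PMB ether survive.

Step 23
Reactants: 35 tetraol
Product: 36 2,9,14-triacetate (C8 hydroxyl free)
Conditions: Ac2O, pyridine, DMAP (cat.), CH2Cl2, 0 °C → rt
Reagents that add atoms: acetic anhydride, CC(=O)OC(C)=O
Why: DMAP-catalysed acetylation esterifies the three secondary hydroxyls; the hindered tertiary C8 hydroxyl does not react.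

Step 24
Reactants: 36 2,9,14-triacetate
Product: 37 alkenyl iodide (C5 iodide)
Conditions: NIS, MeCN/ClCH2CN (4:1), 0 °C → rt
Reagents that add atoms: N-iodosuccinimide, O=C1CCC(=O)N1I
Why: Electrophilic ipso-iododesilylation of the alkenylsilane gives the 2-iodoalkene needed for ring closure; no other alkene is present at this stage.

Step 25
Reactants: 37 alkenyl iodide
Product: 38 primary alcohol (C6–OH)
Conditions: DDQ, CH2Cl2/pH 7 buffer, 0 °C → rt
Reagents that add atoms: none
Why: Oxidative PMB-ether cleavage by DDQ frees the primary C6 hydroxyl; acetates, epoxide and alkenyl iodide are inert.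

Step 26
Reactants: 38 primary alcohol
Product: 39 open-chain aldehyde (C6 aldehyde)
Conditions: Dess–Martin periodinane, pyridine, CH2Cl2, rt
Reagents that add atoms: none
Why: Dess–Martin oxidation of the primary alcohol gives the C6 aldehyde under buffered conditions that do not epimerise C7.

Step 27
Reactants: 39 open-chain aldehyde
Product: 41 macrocyclic (6R)-allylic alcohol (target skeleton, OH in place of Cl, opposite configuration at C6), via alkenylchromium dichloride 40 (not isolated)
Conditions: CrCl2 (10 equiv), NiCl2 (1 mol %), DMSO, rt, 2 mM (slow addition)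
Reagents that add atoms: none
Why: Intramolecular Nozaki–Hiyama–Kishi macrocyclization (nickel-catalysed, chromium-mediated alkenyl addition at high dilution) forms the C5–C6 bond and the ten-membered ring; chelation of chromium between the aldehyde and the C8 hydroxyl is expected to give the 6R alcohol (1,3-anti to the C8 hydroxyl).

Step 28
Reactants: 41 macrocyclic (6R)-allylic alcohol
Product: 42 CNP0104093.2 (target; 1S,2S,6S,7R,8R,9S,10S,11S,14S,17R)
Conditions: PPh3, hexachloroacetone, CH2Cl2, −20 → 0 °C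
Reagents that add atoms: hexachloroacetone, ClC(Cl)(Cl)C(=O)C(Cl)(Cl)Cl
Why: Appel-type chlorodehydroxylation (Magid conditions) is an SN2 displacement of the alkoxyphosphonium ion without allylic transposition, so C6 is inverted to the 6S chloride; the tertiary C8 hydroxyl is too hindered to react.

## Compound list

1 | 4-methoxybenzyl propargyl ether (1-methoxy-4-[(prop-2-yn-1-yloxy)methyl]benzene) | C#CCOCc1ccc(OC)cc1 | starting material
2 | (4-methoxybenzyloxy)allene | C=C=COCc1ccc(OC)cc1 | intermediate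
3 | 2-methylcyclohexane-1,3-dione | CC1C(=O)CCCC1=O | starting material
4 | (S)-2-[1-(4-methoxybenzyloxy)prop-2-en-1-yl]-2-methylcyclohexane-1,3-dione | C=C[C@H](OCc1ccc(OC)cc1)C1(C)C(=O)CCCC1=O | intermediate
5 | (2R,3S)-3-hydroxy-2-[(1S)-1-(4-methoxybenzyloxy)prop-2-en-1-yl]-2-methylcyclohexan-1-one | C=C[C@H](OCc1ccc(OC)cc1)[C@@]1(C)[C@@H](O)CCCC1=O | intermediate
6 | (2R,3S)-3-hydroxy-2-[(1S)-1-hydroxyprop-2-en-1-yl]-2-methylcyclohexan-1-one | C=C[C@H](O)[C@@]1(C)[C@@H](O)CCCC1=O | intermediate
7 | di-tert-butylsilylene acetal of 6 (cis-fused dioxasilinane, vinyl on C2, ketone at C10) | C=C[C@H](O2)[C@@]1(C)[C@@H](O[Si]2(C(C)(C)C)C(C)(C)C)CCCC1=O | intermediate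
8 | trimethyl(vinyl)silane | C=C[Si](C)(C)C | starting material
9 | (1,2-dibromoethyl)trimethylsilane | BrCC(Br)[Si](C)(C)C | intermediate
10 | (1-bromovinyl)trimethylsilane | C=C(Br)[Si](C)(C)C | intermediate
11 | B-alkyl-9-BBN adduct of 7 (boron on C4) | B1(C2CCCC1CCC2)CC[C@H](O3)[C@@]4(C)[C@@H](O[Si]3(C(C)(C)C)C(C)(C)C)CCCC4=O | intermediate
12 | silylene ketone carrying the C3–C4–C5(SiMe3)=CH2 side chain | C=C([Si](C)(C)C)CC[C@H](O3)[C@@]4(C)[C@@H](O[Si]3(C(C)(C)C)C(C)(C)C)CCCC4=O | intermediate
13 | (iodomethyl)trimethylsilane | C[Si](C)(C)CI | starting material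
14 | lithium enolate of 12 (C10–OLi, C10=C11) | C=C([Si](C)(C)C)CC[C@H](O3)[C@@]4(C)[C@@H](O[Si]3(C(C)(C)C)C(C)(C)C)CCC=C4O[Li] | intermediate
15 | C11-(trimethylsilylmethyl) ketone (both C11 epimers) | C=C([Si](C)(C)C)CC[C@H](O3)[C@@]4(C)[C@@H](O[Si]3(C(C)(C)C)C(C)(C)C)CCC(C[Si](C)(C)C)C4=O | intermediate
16 | potassium enolate of 15 | C=C([Si](C)(C)C)CC[C@H](O3)[C@@]4(C)[C@@H](O[Si]3(C(C)(C)C)C(C)(C)C)CCC(C[Si](C)(C)C)=C4O[K] | intermediate
17 | enol triflate (C10–OTf, C10=C11) | C=C([Si](C)(C)C)CC[C@H](O3)[C@@]4(C)[C@@H](O[Si]3(C(C)(C)C)C(C)(C)C)CCC(C[Si](C)(C)C)=C4OS(=O)(=O)C(F)(F)F | intermediate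
18 | fragment 1: ring A allylsilane (C10=C11, CH2SiMe3 on C11) | C=C([Si](C)(C)C)CC[C@H](O3)[C@@]4(C)[C@@H](O[Si]3(C(C)(C)C)C(C)(C)C)CCC(C[Si](C)(C)C)=C4 | intermediate
19 | L-serine | N[C@@H](CO)C(=O)O | starting material
20 | (S)-2,3-dihydroxypropanoic acid (L-glyceric acid) | O[C@@H](CO)C(=O)O | intermediate
21 | methyl (S)-2,2-dimethyl-1,3-dioxolane-4-carboxylate | COC(=O)[C@@H]1COC(C)(C)O1 | intermediate
22 | 1,3-dithiane | C1CSCSC1 | starting material
23 | (S)-(1,3-dithian-2-yl)(2,2-dimethyl-1,3-dioxolan-4-yl)methanone | O=C(C1SCCCS1)[C@@H]1COC(C)(C)O1 | intermediate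
24 | (S)-1-(1,3-dithian-2-yl)-2,3-dihydroxypropan-1-one | O=C(C1SCCCS1)[C@@H](O)CO | intermediate
25 | dibutylstannylene acetal of 24 | O=C(C1SCCCS1)[C@@H]1CO[Sn](CCCC)(CCCC)O1 | intermediate
26 | (S)-1-(1,3-dithian-2-yl)-2-hydroxy-3-(4-methoxybenzyloxy)propan-1-one | O=C(C1SCCCS1)[C@@H](O)COCc1ccc(OC)cc1 | intermediate
27 | 2-bromopropanoyl bromide (racemic) | CC(Br)C(=O)Br | starting material
28 | (2S)-1-(1,3-dithian-2-yl)-3-(4-methoxybenzyloxy)-1-oxopropan-2-yl 2-bromopropanoate (both bromide epimers) | O=C(C1SCCCS1)[C@@H](OC(=O)C(C)Br)COCc1ccc(OC)cc1 | intermediate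
29 | samarium enolate of 28 (O-bound trivalent samarium) | O=C(C1SCCCS1)[C@@H](OC(O[Sm](I)I)=CC)COCc1ccc(OC)cc1 | intermediate
30 | (3R,4S,5S)-4-(1,3-dithian-2-yl)-4-hydroxy-5-[(4-methoxybenzyloxy)methyl]-3-methyloxolan-2-one | C1(SCCCS1)[C@]2(O)[C@@H](C)C(=O)O[C@H]2COCc3ccc(OC)cc3 | intermediate
31 | (3R,4S,5S)-4-(1,3-dithian-2-yl)-5-[(4-methoxybenzyloxy)methyl]-3-methyl-4-(triethylsilyloxy)oxolan-2-one | C1(SCCCS1)[C@]2(O[Si](CC)(CC)CC)[C@@H](C)C(=O)O[C@H]2COCc3ccc(OC)cc3 | intermediate
32 | fragment 2: (2S,3S,4R)-2-[(4-methoxybenzyloxy)methyl]-4-methyl-5-oxo-3-(triethylsilyloxy)oxolane-3-carbaldehyde | O=C[C@]1(O[Si](CC)(CC)CC)[C@@H](C)C(=O)O[C@H]1COCc2ccc(OC)cc2 | intermediate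
33 | coupled homoallylic alcohol (C9–OH, C11=C20 methylene, C8–OTES, silylene on O2/O14, C6–OPMB) | C=C([Si](C)(C)C)CC[C@H](O3)[C@@]4(C)[C@@H](O[Si]3(C(C)(C)C)C(C)(C)C)CCC(=C)[C@@H]4[C@H](O)[C@]5(O[Si](CC)(CC)CC)[C@@H](C)C(=O)O[C@H]5COCc6ccc(OC)cc6 | intermediate
34 | 11,20-epoxide of 33 (11S) | C=C([Si](C)(C)C)CC[C@H](O3)[C@@]4(C)[C@@H](O[Si]3(C(C)(C)C)C(C)(C)C)CC[C@@]7(CO7)[C@@H]4[C@H](O)[C@]5(O[Si](CC)(CC)CC)[C@@H](C)C(=O)O[C@H]5COCc6ccc(OC)cc6 | intermediate
35 | tetraol (hydroxyls at C2, C8, C9, C14; epoxide; C6–OPMB; C5 alkenylsilane) | C=C([Si](C)(C)C)CC[C@H](O)[C@@]4(C)[C@@H](O)CC[C@@]7(CO7)[C@@H]4[C@H](O)[C@]5(O)[C@@H](C)C(=O)O[C@H]5COCc6ccc(OC)cc6 | intermediate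
36 | 2,9,14-triacetate (C8–OH free) | C=C([Si](C)(C)C)CC[C@H](OC(C)=O)[C@@]4(C)[C@@H](OC(C)=O)CC[C@@]7(CO7)[C@@H]4[C@H](OC(C)=O)[C@]5(O)[C@@H](C)C(=O)O[C@H]5COCc6ccc(OC)cc6 | intermediate
37 | alkenyl iodide (C5–I, C6–OPMB) | C=C(I)CC[C@H](OC(C)=O)[C@@]4(C)[C@@H](OC(C)=O)CC[C@@]7(CO7)[C@@H]4[C@H](OC(C)=O)[C@]5(O)[C@@H](C)C(=O)O[C@H]5COCc6ccc(OC)cc6 | intermediate
38 | primary alcohol (C6–OH) | C=C(I)CC[C@H](OC(C)=O)[C@@]4(C)[C@@H](OC(C)=O)CC[C@@]7(CO7)[C@@H]4[C@H](OC(C)=O)[C@]5(O)[C@@H](C)C(=O)O[C@H]5CO | intermediate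
39 | open-chain aldehyde (C6 aldehyde, C5 alkenyl iodide) | C=C(I)CC[C@H](OC(C)=O)[C@@]4(C)[C@@H](OC(C)=O)CC[C@@]7(CO7)[C@@H]4[C@H](OC(C)=O)[C@]5(O)[C@@H](C)C(=O)O[C@H]5C=O | intermediate
40 | alkenylchromium dichloride from 39 | C=C([Cr](Cl)Cl)CC[C@H](OC(C)=O)[C@@]4(C)[C@@H](OC(C)=O)CC[C@@]7(CO7)[C@@H]4[C@H](OC(C)=O)[C@]5(O)[C@@H](C)C(=O)O[C@H]5C=O | intermediate
41 | macrocyclic (6R)-allylic alcohol | C=C1CC[C@H](OC(C)=O)[C@@]2(C)[C@@H](OC(C)=O)CC[C@@]3(CO3)[C@@H]2[C@H](OC(C)=O)[C@]2(O)[C@@H](C)C(=O)O[C@H]2[C@@H]1O | intermediate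
42 | CNP0104093.2: 2,9,14-triacetoxy-6-chloro-11,20-epoxy-8-hydroxybriar-5(16)-ene γ-lactone (C19 carbonyl to O–C7) | C=C1CC[C@H](OC(C)=O)[C@@]2(C)[C@@H](OC(C)=O)CC[C@@]3(CO3)[C@@H]2[C@H](OC(C)=O)[C@]2(O)[C@@H](C)C(=O)O[C@H]2[C@H]1Cl | target

## Step count and risks

Total step count: 28.

Longest linear sequence: 18 steps (steps 1–5, 7–10, then 20–28). The chain from L-serine (steps 11–19, then 20–28) is equally long.

The stereochemical outcomes of steps 20, 21 and 27 are predictions from models, not established results; these are the three steps most likely to fail.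

**Step 20 (union of two hindered partners).** The allylsilane may protodesilylate before it adds to the neopentyl aldehyde, or the syn selectivity may be poor. The fallback sets out from 18 (with 32) and comes back at 33. Compound 18 is treated with NBS in CH2Cl2 at −78 °C (bromodesilylation with allyl shift) to give the allylic bromide F1. F1 and 32 are joined by a Nozaki–Hiyama allylation (CrCl2, THF), which runs through the more reactive allylchromium and a closed chair transition state and therefore gives the C9-epimeric alcohol F2. Dess–Martin oxidation of F2 gives the β,γ-unsaturated C9 ketone F3. Felkin–Anh reduction of F3 with LiBH(s-Bu)3 at −78 °C (hydride anti to the quaternary C1 substituent on C10) then gives 33.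

**Step 21 (face of the epoxidation).** If the directing effect of the C9 hydroxyl is too weak, oxygen will enter from the less hindered equatorial face and give the C11 epimer. The fallback sets out from 33 and comes back at 34. Compound 33 is treated with NBS in wet DME: the bromonium ion forms on the less hindered face and water opens it at the tertiary C11 from the opposite, axial face, giving the bromohydrin F4. Ring closure of F4 with DBU gives 34, so the intrinsic facial bias now works for the desired epimer.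

**Step 27 (ring closure and C6 configuration).** The ten-membered ring may close with the wrong face of the aldehyde. The fallback sets out from 39 and comes back at 41. The Nozaki–Hiyama–Kishi closure is run as before; if it gives mainly the (6S)-alcohol F5 or a mixture, the crude alcohol is oxidised with Dess–Martin periodinane to the cross-conjugated C6 enone F6. F6 is reduced with Me4NBH(OAc)3 in MeCN/AcOH, where hydride is delivered from the boron bound to the C8 hydroxyl (Evans–Saksena, 1,3-anti), giving 41. C6 is then set by a directed reduction and no longer by the cyclization.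

## Further compounds

F1 | step 20 | allylic bromide from 18 (C10–Br, C11=C20 methylene; C10 epimers) | C=C([Si](C)(C)C)CC[C@H](O3)[C@@]4(C)[C@@H](O[Si]3(C(C)(C)C)C(C)(C)C)CCC(=C)C4Br
F2 | step 20 | C9 epimer of 33 | C=C([Si](C)(C)C)CC[C@H](O3)[C@@]4(C)[C@@H](O[Si]3(C(C)(C)C)C(C)(C)C)CCC(=C)[C@@H]4[C@@H](O)[C@]5(O[Si](CC)(CC)CC)[C@@H](C)C(=O)O[C@H]5COCc6ccc(OC)cc6
F3 | step 20 | C9 ketone (β,γ-unsaturated) | C=C([Si](C)(C)C)CC[C@H](O3)[C@@]4(C)[C@@H](O[Si]3(C(C)(C)C)C(C)(C)C)CCC(=C)[C@@H]4C(=O)[C@]5(O[Si](CC)(CC)CC)[C@@H](C)C(=O)O[C@H]5COCc6ccc(OC)cc6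
F4 | step 21 | bromohydrin of 33 (C11–OH, C20–Br) | C=C([Si](C)(C)C)CC[C@H](O3)[C@@]4(C)[C@@H](O[Si]3(C(C)(C)C)C(C)(C)C)CC[C@@](O)(CBr)[C@@H]4[C@H](O)[C@]5(O[Si](CC)(CC)CC)[C@@H](C)C(=O)O[C@H]5COCc6ccc(OC)cc6
F5 | step 27 | (6S)-alcohol, C6 epimer of 41 | C=C1CC[C@H](OC(C)=O)[C@@]2(C)[C@@H](OC(C)=O)CC[C@@]3(CO3)[C@@H]2[C@H](OC(C)=O)[C@]2(O)[C@@H](C)C(=O)O[C@H]2[C@H]1O
F6 | step 27 | C6 enone | C=C1CC[C@H](OC(C)=O)[C@@]2(C)[C@@H](OC(C)=O)CC[C@@]3(CO3)[C@@H]2[C@H](OC(C)=O)[C@]2(O)[C@@H](C)C(=O)O[C@H]2C1=O
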